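A direct plan would fuse a ring-A phenol with a ring-B coumarin: ester A1 would be dibrominated (A2), methoxylated
twice with NaOMe/CuBr (A3) and decarboxylated to phenol A4; A4 would then be melted at 240–250 °C with the
4-hydroxycoumarin A5, so that the lactone opens, its acyl group shifts to carbon (diketone A6) and ring C closes.
Weakest would be: (a) the melt, an unprecedented lactone opening/acyl shift that spends both finished fragments and
leaves the closure of A6 (A-ring OH on C2 or 2'-OH on C4) to chance; (b) the copper-catalysed methoxylation of the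
unprotected bromophenol A2, which with bromination and decarboxylation costs three steps for one air-sensitive C6
phenol; (c) the 250 °C synthesis of A5 from an unprotected hydroquinone, where only sterics tell two OH groups apart.

The new route cuts ring A at C7–C8 and C5–C6 and ring C at O1–C8a, C2–C3 and C4–C4a; ring B is bought, ring C (a
4-pyranone) arises second, ring A last. The feature used: around ring A the oxygen-bearing carbons C5, C7 and C8a
alternate with the carbanion-type carbons C4a, C6 and C8, and C3, C6 and C8 each carry OMe, so the chromone is a folded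
chain of three methoxyacetyl units (C3–C4, C8–C8a, C6–C7), one ester carbon (C5 on C4a) and a ring-B benzoate (C2).
No free pentaoxygenated phenol, no copper methoxylation and no melt occur, and no closure chooses between two phenolic
OH groups, because O1 is fixed in ring C before ring A exists.

Key step: step 6

Assumption: the 1,3-dicarbonyl compounds 8, 9 and 12 are written as keto forms although they will exist mainly as enols or metal chelates; atoms of 10 and 12 are given flavone numbers (side-chain CH(OMe) = C8, pyranone C2 = C8a, pyranone C3 = C4a, ester carbon = C5).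

Step 1
Reactants: 1 2-methoxybenzene-1,4-diol (methoxyhydroquinone)
Product: 2 1,4-bis(benzyloxy)-2-methoxybenzene
Conditions: BnBr (2.3 equiv), K2CO3 (3 equiv), DMF, 60 °C, N2
Reagents that add atoms: benzyl bromide, BrCc1ccccc1
Why: Williamson ether synthesis; both phenoxides are benzylated by SN2 on benzyl bromide, and nitrogen keeps the hydroquinone from oxidising before it is capped.

Step 2
Reactants: 2 1,4-bis(benzyloxy)-2-methoxybenzene
Product: 3 1,4-bis(benzyloxy)-2-bromo-5-methoxybenzene
Conditions: NBS (1.0 equiv), MeCN, 0 °C to rt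
Reagents that add atoms: N-bromosuccinimide, O=C1CCC(=O)N1Br
Why: Electrophilic aromatic bromination; C5 is the only position that is para to one oxygen (OMe), ortho to another and not flanked by two substituents, as in the bromination of 1,2,4-trialkoxybenzenes.

Step 3
Reactants: 3 1,4-bis(benzyloxy)-2-bromo-5-methoxybenzene
Product: 5 methyl 2,5-bis(benzyloxy)-4-methoxybenzoate, via aryllithium 4 (not isolated)
Conditions: n-BuLi (1.05 equiv), THF, −78 °C; cannulated into ClCO2Me (3 equiv), THF, −78 °C to rt
Reagents that add atoms: methyl chloroformate, COC(=O)Cl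
Why: Bromine–lithium exchange followed by C-acylation of the aryllithium with a chloroformate; inverse addition into excess chloroformate at −78 °C should prevent a second addition, and the exchange is faster than benzylic deprotonation.

Step 4
Reactants: 6 methyl 4-methoxy-3-oxobutanoate; 7 2-methoxyacetyl chloride
Product: 8 methyl 4-methoxy-2-(2-methoxyacetyl)-3-oxobutanoate
Conditions: MgCl2 (1.0 equiv), pyridine (2.0 equiv), CH2Cl2, 0 °C to rt; 1 M HCl
Reagents that add atoms: none
Why: Magnesium-mediated C-acylation of a beta-keto ester (MgCl2/amine conditions); the chelated magnesium enolate of 6 reacts at C2, and the product, a triacylmethane with two identical methoxyacetyl arms, rests as its magnesium chelate and is not acylated again.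

Step 5
Reactants: 8 methyl 4-methoxy-2-(2-methoxyacetyl)-3-oxobutanoate; 5 methyl 2,5-bis(benzyloxy)-4-methoxybenzoate
Product: 10 methyl 6-[2,5-bis(benzyloxy)-4-methoxyphenyl]-5-methoxy-2-(methoxymethyl)-4-oxo-4H-pyran-3-carboxylate, via triketo ester 9 (not isolated)
Conditions: 8 (2.0 equiv), LiN(iPr)2 (4.1 equiv), THF, −78 to 0 °C; 5 (1.0 equiv), 0 °C to rt; AcOH, −78 °C; then p-TsOH·H2O (0.1 equiv), toluene, 80 °C
Reagents that add atoms: none
Why: Claisen aroylation of a triacylmethane dianion (formed at one of two equivalent CH2OMe groups, as with dehydroacetic acid and 3-acyltetramic acids; the second equivalent of dianion takes up the acidic proton of 9), followed by acid cyclodehydration of the 1,3,5-triketone to the 4-pyranone, in which ketone–ketone closure is expected to outrun lactonisation onto the ester as in the acid closure of 3,5,7-triketo esters to gamma-pyrones.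

Step 6
Reactants: 10 methyl 6-[2,5-bis(benzyloxy)-4-methoxyphenyl]-5-methoxy-2-(methoxymethyl)-4-oxo-4H-pyran-3-carboxylate; 11 methyl 2-methoxyacetate
Product: 13 2-[2,5-bis(benzyloxy)-4-methoxyphenyl]-5,7-dihydroxy-3,6,8-trimethoxy-4H-chromen-4-one, via side-chain ketone 12 (not isolated)
Conditions: LiN(SiMe3)2 (2.2 equiv), THF, −78 °C; 11 (1.3 equiv), −78 to 0 °C; LiN(iPr)2 (2.2 equiv), −78 to 0 °C; 1 M HCl
Reagents that add atoms: none
Why: Proposed new method: LiN(SiMe3)2 deprotonates the 2-CH2OMe group of 10 (the only acidic C–H) to a trienolate spread over the C4 carbonyl and the C5 ester, its side-chain carbon C8 is acylated by 11 (Claisen condensation, C7–C8) to ketone 12, which stays as its C8 enolate, and LiN(iPr)2 then forms the C6 carbanion, which attacks the neighbouring ring ester (Dieckmann condensation, C5–C6, 6-(enolexo)-exo-trig) so that loss of methoxide and two enolisations give aromatic ring A with 5-OH and 7-OH free and 6-OMe and 8-OMe in place. The closest known reaction types are the lateral-anion Claisen–Dieckmann benzannulation of o-toluates and 2-(2-oxoalkyl)benzoates to naphthalene-1,3-diols and the side-chain acylation of 2-alkyl-4-pyranone anions; new is a monocyclic 4-pyranone-3-carboxylate in the role of the toluate, so that ring A of a chromone is built on ring C. No stereocentre results, since C6 and C8 of 12 are enolisable and end as sp2 carbons. The step needs side-chain (gamma) rather than ring (alpha) acylation of the trienolate and C- rather than O-attack on the ring ester: C4a is fully substituted, the enol lactone from O-attack would be reopened by the methoxide present, and aromatisation makes the C-closure irreversible.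

Step 7
Reactants: 13 2-[2,5-bis(benzyloxy)-4-methoxyphenyl]-5,7-dihydroxy-3,6,8-trimethoxy-4H-chromen-4-one
Product: 14 5,7-dihydroxy-2-(2,5-dihydroxy-4-methoxyphenyl)-3,6,8-trimethoxy-4H-chromen-4-one (5,7,2',5'-tetrahydroxy-3,6,8,4'-tetramethoxyflavone)
Conditions: H2 (1 atm), Pd/C (10% Pd on carbon), EtOAc–MeOH, rt; filtration under Ar
Reagents that add atoms: none
Why: Catalytic hydrogenolysis of the two aryl benzyl ethers; the tetrasubstituted C2–C3 double bond of a 3-methoxyflavone should not be reduced at 1 atm and room temperature, and work-up under argon protects the hydroquinone ring B.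

Compound list
1 | 2-methoxybenzene-1,4-diol (methoxyhydroquinone) | COc1cc(O)ccc1O | starting material
2 | 1,4-bis(benzyloxy)-2-methoxybenzene | COc1cc(OCc2ccccc2)ccc1OCc1ccccc1 | intermediate
3 | 1,4-bis(benzyloxy)-2-bromo-5-methoxybenzene | COc1cc(OCc2ccccc2)c(Br)cc1OCc1ccccc1 | intermediate
4 | [2,5-bis(benzyloxy)-4-methoxyphenyl]lithium (not isolated) | [Li]c1cc(OCc2ccccc2)c(OC)cc1OCc1ccccc1 | intermediate
5 | methyl 2,5-bis(benzyloxy)-4-methoxybenzoate | COC(=O)c1cc(OCc2ccccc2)c(OC)cc1OCc1ccccc1 | intermediate
6 | methyl 4-methoxy-3-oxobutanoate | COCC(=O)CC(=O)OC | starting material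
7 | 2-methoxyacetyl chloride | COCC(=O)Cl | starting material
8 | methyl 4-methoxy-2-(2-methoxyacetyl)-3-oxobutanoate | COCC(=O)C(C(=O)OC)C(=O)COC | intermediate
9 | methyl 5-[2,5-bis(benzyloxy)-4-methoxyphenyl]-4-methoxy-2-(2-methoxyacetyl)-3,5-dioxopentanoate (not isolated) | COCC(=O)C(C(=O)OC)C(=O)C(OC)C(=O)c1cc(OCc2ccccc2)c(OC)cc1OCc1ccccc1 | intermediate
10 | methyl 6-[2,5-bis(benzyloxy)-4-methoxyphenyl]-5-methoxy-2-(methoxymethyl)-4-oxo-4H-pyran-3-carboxylate | COCc1oc(-c2cc(OCc3ccccc3)c(OC)cc2OCc2ccccc2)c(OC)c(=O)c1C(=O)OC | intermediate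
11 | methyl 2-methoxyacetate | COCC(=O)OC | starting material
12 | methyl 6-[2,5-bis(benzyloxy)-4-methoxyphenyl]-2-(1,3-dimethoxy-2-oxopropyl)-5-methoxy-4-oxo-4H-pyran-3-carboxylate (not isolated) | COCC(=O)C(OC)c1oc(-c2cc(OCc3ccccc3)c(OC)cc2OCc2ccccc2)c(OC)c(=O)c1C(=O)OC | intermediate
13 | 2-[2,5-bis(benzyloxy)-4-methoxyphenyl]-5,7-dihydroxy-3,6,8-trimethoxy-4H-chromen-4-one | COc1cc(OCc2ccccc2)c(-c2oc3c(OC)c(O)c(OC)c(O)c3c(=O)c2OC)cc1OCc1ccccc1 | intermediate
14 | 5,7-dihydroxy-2-(2,5-dihydroxy-4-methoxyphenyl)-3,6,8-trimethoxy-4H-chromen-4-one | COc1cc(O)c(-c2oc3c(OC)c(O)c(OC)c(O)c3c(=O)c2OC)cc1O | target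

Total step count: 7. Longest linear sequence: 6 steps (steps 1, 2, 3, 5, 6, 7).

Steps most likely to fail

Step 6 (key step). What may go wrong: closure on oxygen instead of carbon (the C8 enolate oxygen of 12 attacks the ring ester and the enol lactone persists), or stalling at the mono-enolate of 12 because the second deprotonation at C6 is incomplete. Fallback with known chemistry, forming ring C last by the Allan–Robinson flavonol synthesis; it sets out from 5 and comes back at 13, and it accepts the three-step preparation of phenol A4 but not the melt. Ester 5 would be saponified (LiOH, THF–H2O) to 2,5-bis(benzyloxy)-4-methoxybenzoic acid F1; part of it would be dehydrated (DCC, CH2Cl2) to 2,5-bis(benzyloxy)-4-methoxybenzoic anhydride F2 and part neutralised (KOH, MeOH) to potassium 2,5-bis(benzyloxy)-4-methoxybenzoate F3. Phenol A4 (from A1 by way of A2 and A3) would be acylated with methoxyacetonitrile (ZnCl2, HCl, Et2O; then hot water; Hoesch reaction) to 2-methoxy-1-(2,4,6-trihydroxy-3,5-dimethoxyphenyl)ethan-1-one F4. Heating F4 with F2 and F3 at 170–180 °C and cleaving surplus O-aroyl groups with KOH in aqueous MeOH should give 13, since both ortho OH groups of the symmetric ring A lead to the same flavone.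

Step 5. What may go wrong: incomplete or oxygen-directed aroylation of the triacylmethane dianion by the hindered, electron-rich ester 5, with proton transfer returning 8. Fallback that forms the aryl ketone bond first; it sets out from 6 and 5 and comes back at 9. The gamma-dianion of 6 (NaH, then n-BuLi, THF, 0 °C) would be aroylated by 5 at its methoxy-bearing carbon to methyl 5-[2,5-bis(benzyloxy)-4-methoxyphenyl]-4-methoxy-3,5-dioxopentanoate F5, kept cold to avoid lactonisation. F5 would then be C-acylated with 7 (MgCl2, pyridine, CH2Cl2) at C2, the tertiary methoxy-bearing C4 being too hindered, to give 9, which is closed to 10 under the acid conditions of step 5.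

Step 7. What may go wrong: over-reduction of the C2–C3 double bond, or oxidation of the freed hydroquinone ring B to the quinone on the catalyst when air is admitted. Fallback without any reducing agent; it sets out from 13 and comes back at 14. The benzyl ethers would be cleaved by a Lewis acid with a cation scavenger (BCl3, pentamethylbenzene, CH2Cl2, −78 °C, MeOH quench at −78 °C), stopped before chelation-assisted demethylation next to the C4 carbonyl can begin; no new compound is made on the way.

Further compounds
F1 | step 6 | 2,5-bis(benzyloxy)-4-methoxybenzoic acid | OC(=O)c1cc(OCc2ccccc2)c(OC)cc1OCc1ccccc1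
F2 | step 6 | 2,5-bis(benzyloxy)-4-methoxybenzoic anhydride | O=C(OC(=O)c1cc(OCc2ccccc2)c(OC)cc1OCc1ccccc1)c1cc(OCc2ccccc2)c(OC)cc1OCc1ccccc1
F3 | step 6 | potassium 2,5-bis(benzyloxy)-4-methoxybenzoate | [K+].[O-]C(=O)c1cc(OCc2ccccc2)c(OC)cc1OCc1ccccc1
F4 | step 6 | 2-methoxy-1-(2,4,6-trihydroxy-3,5-dimethoxyphenyl)ethan-1-one | COCC(=O)c1c(O)c(OC)c(O)c(OC)c1O
F5 | step 5 | methyl 5-[2,5-bis(benzyloxy)-4-methoxyphenyl]-4-methoxy-3,5-dioxopentanoate | COC(=O)CC(=O)C(OC)C(=O)c1cc(OCc2ccccc2)c(OC)cc1OCc1ccccc1
F0 | step 7 | none | none
A1 | direct plan | methyl 2,4,6-trihydroxybenzoate | COC(=O)c1c(O)cc(O)cc1O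
A2 | direct plan | methyl 3,5-dibromo-2,4,6-trihydroxybenzoate | COC(=O)c1c(O)c(Br)c(O)c(Br)c1O
A3 | direct plan | methyl 2,4,6-trihydroxy-3,5-dimethoxybenzoate | COC(=O)c1c(O)c(OC)c(O)c(OC)c1O
A4 | direct plan | 2,4-dimethoxybenzene-1,3,5-triol | COc1c(O)cc(O)c(OC)c1O
A5 | direct plan | 4,6-dihydroxy-3,7-dimethoxy-2H-chromen-2-one | COc1cc2oc(=O)c(OC)c(O)c2cc1O
A6 | direct plan | 1-(2,5-dihydroxy-4-methoxyphenyl)-2-methoxy-3-(2,4,6-trihydroxy-3,5-dimethoxyphenyl)propane-1,3-dione | COc1cc(O)c(cc1O)C(=O)C(OC)C(=O)c1c(O)c(OC)c(O)c(OC)c1O
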